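**Strategy**

Everything rests on disconnecting the aryl ether bond O1–C8a of the pyranone ring C. C8a of ring A is ortho to the C4 ketone (C4=O/C4a=C8a is a vinylogous acyl unit) and meta to both ring-A oxygens, so a fluorine there should be displaced by the C2 alkoxide in an intramolecular addition–elimination. This closes ring C in one operation without making or breaking any bond at C2, so a carbinol centre set earlier by asymmetric transfer hydrogenation is carried through unchanged. The precursor is an open-chain (S)-β-hydroxy ketone joining a 2-fluoro-4,6-dimethoxy-3-prenylphenyl ketone to the protected ring-B carbinol, assembled by acylation of an aryllithium with a Weinreb amide.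

Key step: step 7

Remark on the chemistry: the stereodescriptor of the target corresponds to (2S). Flavanone numbering is used (O1, C2, C3, C4, C4a, C5–C8, C8a; ring A is the benzo ring, ring B the aryl group at C2, ring C the pyranone). MOM = methoxymethyl, prenyl = 3-methylbut-2-en-1-yl.

**Route**

Step 1
Reactants: 1 1-(3-hydroxy-4-methoxyphenyl)ethan-1-one; 2 chloromethyl methyl ether
Product: 3 1-[4-methoxy-3-(methoxymethoxy)phenyl]ethan-1-one
Conditions: MOMCl (1.5 equiv), i-Pr2NEt (2 equiv), CH2Cl2, 0 °C → rt
Reagents that add atoms: chloromethyl methyl ether, COCCl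
Why: Base-mediated O-alkylation of the phenol with the reactive α-chloro ether (MOM protection) masks the only acidic O–H before the enolate and organometallic steps.

Step 2
Reactants: 3 1-[4-methoxy-3-(methoxymethoxy)phenyl]ethan-1-one; 4 diethyl carbonate
Product: 5 ethyl 3-[4-methoxy-3-(methoxymethoxy)phenyl]-3-oxopropanoate
Conditions: NaH (2.5 equiv), (EtO)2CO (3 equiv), THF, 65 °C; AcOH, 0 °C
Reagents that add atoms: diethyl carbonate, CCOC(=O)OCC
Why: Crossed Claisen condensation, in which the sodium enolate of the methyl ketone is C-acylated by the non-enolisable carbonate and the reaction is driven by deprotonation of the β-keto ester formed.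

Step 3
Reactants: 5 ethyl 3-[4-methoxy-3-(methoxymethoxy)phenyl]-3-oxopropanoate
Product: 6 ethyl (3S)-3-hydroxy-3-[4-methoxy-3-(methoxymethoxy)phenyl]propanoate
Conditions: RuCl[(S,S)-TsDPEN](p-cymene) (1 mol%), HCO2H/Et3N (5:2), DMF, 40 °C
Reagents that add atoms: none
Why: Noyori–Ikariya asymmetric transfer hydrogenation of the aryl ketone; the (S,S)-catalyst, which reduces aryl alkyl ketones to (S)-1-arylalkanols through a CH/π-controlled six-membered hydride/proton transfer, should set the carbinol carbon as S and leave the ester untouched.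

Step 4
Reactants: 6 ethyl (3S)-3-hydroxy-3-[4-methoxy-3-(methoxymethoxy)phenyl]propanoate; 7 N,O-dimethylhydroxylamine hydrochloride
Product: 8 (3S)-3-hydroxy-N-methoxy-3-[4-methoxy-3-(methoxymethoxy)phenyl]-N-methylpropanamide
Conditions: MeNHOMe·HCl (3 equiv), i-PrMgCl (7 equiv), THF, −20 → 0 °C
Reagents that add atoms: N,O-dimethylhydroxylamine hydrochloride, CNOC.Cl
Why: Weinreb amide formation by attack of the magnesium amide ClMgN(OMe)Me on the ester, with the hydroxyl carried as its magnesium alkoxide so that the stereocentre is not involved.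

Step 5
Reactants: 9 1-fluoro-3,5-dimethoxybenzene; 10 prenyl bromide (1-bromo-3-methylbut-2-ene)
Product: 12 1-fluoro-3,5-dimethoxy-2-(3-methylbut-2-en-1-yl)benzene, via aryllithium 11 (not isolated)
Conditions: n-BuLi (1.05 equiv), THF, −78 °C; CuBr·SMe2 (10 mol%), prenyl bromide, −78 → −40 °C
Reagents that add atoms: prenyl bromide, CC(C)=CCBr
Why: Directed ortho-metalation at −78 °C should occur at the C–H flanked by fluorine and methoxy (the most acidic ring position, whereas the position between the two methoxy groups is expected to metalate only at higher temperature), and the aryllithium is then allylated at the primary carbon of prenyl bromide under monovalent-copper catalysis before LiF can be lost.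

Step 6
Reactants: 12 1-fluoro-3,5-dimethoxy-2-(3-methylbut-2-en-1-yl)benzene; 8 (3S)-3-hydroxy-N-methoxy-3-[4-methoxy-3-(methoxymethoxy)phenyl]-N-methylpropanamide
Product: 16 (3S)-1-[2-fluoro-4,6-dimethoxy-3-(3-methylbut-2-en-1-yl)phenyl]-3-hydroxy-3-[4-methoxy-3-(methoxymethoxy)phenyl]propan-1-one, via aryllithium 13 (not isolated), via chloromagnesium alkoxide 14 (not isolated), via tetrahedral adduct 15 (not isolated)
Conditions: 12 (1.3 equiv), n-BuLi (1.25 equiv), THF, −78 °C; separately 8, i-PrMgCl (1.0 equiv), THF, −40 °C; combined at −78 °C, then −78 → −50 °C; aq. NH4Cl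
Reagents that add atoms: none
Why: A second directed ortho-metalation at the remaining fluorine/methoxy-flanked C–H gives an aryllithium that is acylated by the Weinreb amide (Weinreb ketone synthesis), the chelated tetrahedral adduct preventing over-addition and the magnesium alkoxide shielding the carbinol, whose configuration is unchanged.

Step 7
Reactants: 16 (3S)-1-[2-fluoro-4,6-dimethoxy-3-(3-methylbut-2-en-1-yl)phenyl]-3-hydroxy-3-[4-methoxy-3-(methoxymethoxy)phenyl]propan-1-one
Product: 18 (2S)-5,7-dimethoxy-2-[4-methoxy-3-(methoxymethoxy)phenyl]-8-(3-methylbut-2-en-1-yl)-2,3-dihydro-4H-chromen-4-one, via sodium alkoxide 17 (not isolated)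
Conditions: NaN(SiMe3)2 (1.0 equiv), THF (0.02 M), −78 → 0 °C; AcOH
Reagents that add atoms: none
Why: Deprotonation of the secondary hydroxyl gives alkoxide 17, whose oxygen adds to C8a to give a Meisenheimer-type adduct with the charge delocalised into the C4 carbonyl, and loss of fluoride as NaF makes the closure irreversible (intramolecular SNAr, addition–elimination). The closest known reaction type is the base-mediated cyclisation of 2-fluorophenyl β-hydroxy ketones to chroman-4-ones. Ring C closes as a six-membered ring by attack of O1 on the sp2 carbon C8a, a 6-endo-trig closure with respect to the in-ring C8a=C4a–C4=O unit, which is a favoured mode. No new stereocentre forms, and C2 keeps its S configuration because none of its bonds takes part. The step needs chemoselectivity for cyclisation over retro-aldol cleavage and β-elimination, which the low temperature, the single equivalent of base, the high dilution and the ortho-ketone activation of the only C–F bond should secure. Site selectivity for C8a over the other ortho carbon (C5, bearing OMe) follows from fluoride being by far the better SNAr leaving group, and both methoxy groups, being meta to C8a, do not deactivate that carbon.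

Step 8
Reactants: 18 (2S)-5,7-dimethoxy-2-[4-methoxy-3-(methoxymethoxy)phenyl]-8-(3-methylbut-2-en-1-yl)-2,3-dihydro-4H-chromen-4-one
Product: 19 (2S)-5-hydroxy-7-methoxy-2-[4-methoxy-3-(methoxymethoxy)phenyl]-8-(3-methylbut-2-en-1-yl)-2,3-dihydro-4H-chromen-4-one
Conditions: MgI2·OEt2 (3 equiv), THF, 55 °C; aq. NH4Cl, Na2S2O3
Reagents that add atoms: none
Why: Chelation-controlled ether cleavage, in which magnesium bound between the C4 carbonyl and O5 activates only the peri methyl ether for SN2 attack by iodide, a selectivity known for 5-methoxyflavanones carrying an 8-prenyl group, so the 7- and 4'-methyl ethers, the MOM ether, the alkene and C2 should be left alone.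

Step 9
Reactants: 19 (2S)-5-hydroxy-7-methoxy-2-[4-methoxy-3-(methoxymethoxy)phenyl]-8-(3-methylbut-2-en-1-yl)-2,3-dihydro-4H-chromen-4-one
Product: 20 (2S)-5-hydroxy-2-(3-hydroxy-4-methoxyphenyl)-7-methoxy-8-(3-methylbut-2-en-1-yl)-2,3-dihydro-4H-chromen-4-one (target)
Conditions: HCl (3 M aq.), MeOH, 40 °C
Reagents that add atoms: none
Why: Acid-catalysed acetal exchange removes the MOM group as dimethoxymethane under conditions in which the prenyl group (no free ortho hydroxyl) and the hydrogen-bonded 5-hydroxyflavanone, including C2, are expected to survive.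

**Compound list**

1 | 1-(3-hydroxy-4-methoxyphenyl)ethan-1-one | CC(=O)c1ccc(OC)c(O)c1 | starting material
2 | chloromethyl methyl ether | COCCl | starting material
3 | 1-[4-methoxy-3-(methoxymethoxy)phenyl]ethan-1-one | CC(=O)c1ccc(OC)c(OCOC)c1 | intermediate
4 | diethyl carbonate | CCOC(=O)OCC | starting material
5 | ethyl 3-[4-methoxy-3-(methoxymethoxy)phenyl]-3-oxopropanoate | CCOC(=O)CC(=O)c1ccc(OC)c(OCOC)c1 | intermediate
6 | ethyl (3S)-3-hydroxy-3-[4-methoxy-3-(methoxymethoxy)phenyl]propanoate | CCOC(=O)C[C@H](O)c1ccc(OC)c(OCOC)c1 | intermediate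
7 | N,O-dimethylhydroxylamine hydrochloride | CNOC.Cl | starting material
8 | (3S)-3-hydroxy-N-methoxy-3-[4-methoxy-3-(methoxymethoxy)phenyl]-N-methylpropanamide | CON(C)C(=O)C[C@H](O)c1ccc(OC)c(OCOC)c1 | intermediate
9 | 1-fluoro-3,5-dimethoxybenzene | COc1cc(F)cc(OC)c1 | starting material
10 | prenyl bromide (1-bromo-3-methylbut-2-ene) | CC(C)=CCBr | starting material
11 | (2-fluoro-4,6-dimethoxyphenyl)lithium | [Li]c1c(F)cc(OC)cc1OC | intermediate
12 | 1-fluoro-3,5-dimethoxy-2-(3-methylbut-2-en-1-yl)benzene | COc1cc(F)c(CC=C(C)C)c(OC)c1 | intermediate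
13 | [2-fluoro-4,6-dimethoxy-3-(3-methylbut-2-en-1-yl)phenyl]lithium | [Li]c1c(F)c(CC=C(C)C)c(OC)cc1OC | intermediate
14 | chloromagnesium alkoxide of amide 8 | CON(C)C(=O)C[C@H](O[Mg]Cl)c1ccc(OC)c(OCOC)c1 | intermediate
15 | tetrahedral adduct of 13 and 14 (lithium N,O-hemiaminalate, chloromagnesium alkoxide; new carbon unassigned) | CON(C)C(O[Li])(C[C@H](O[Mg]Cl)c1ccc(OC)c(OCOC)c1)c1c(F)c(CC=C(C)C)c(OC)cc1OC | intermediate
16 | (3S)-1-[2-fluoro-4,6-dimethoxy-3-(3-methylbut-2-en-1-yl)phenyl]-3-hydroxy-3-[4-methoxy-3-(methoxymethoxy)phenyl]propan-1-one | COCOc1cc([C@@H](O)CC(=O)c2c(F)c(CC=C(C)C)c(OC)cc2OC)ccc1OC | intermediate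
17 | sodium alkoxide of 16 | COCOc1cc([C@@H]([O-])CC(=O)c2c(F)c(CC=C(C)C)c(OC)cc2OC)ccc1OC.[Na+] | intermediate
18 | (2S)-5,7-dimethoxy-2-[4-methoxy-3-(methoxymethoxy)phenyl]-8-(3-methylbut-2-en-1-yl)-2,3-dihydro-4H-chromen-4-one | COCOc1cc([C@@H]2CC(=O)c3c(OC)cc(OC)c(CC=C(C)C)c3O2)ccc1OC | intermediate
19 | (2S)-5-hydroxy-7-methoxy-2-[4-methoxy-3-(methoxymethoxy)phenyl]-8-(3-methylbut-2-en-1-yl)-2,3-dihydro-4H-chromen-4-one | COCOc1cc([C@@H]2CC(=O)c3c(O)cc(OC)c(CC=C(C)C)c3O2)ccc1OC | intermediate
20 | (2S)-5-hydroxy-2-(3-hydroxy-4-methoxyphenyl)-7-methoxy-8-(3-methylbut-2-en-1-yl)-2,3-dihydro-4H-chromen-4-one | COc1ccc([C@@H]2CC(=O)c3c(O)cc(OC)c(CC=C(C)C)c3O2)cc1O | target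

**Step count and risks**

Total steps: 9. Longest linear sequence: 8 (steps 1–4, then 6–9); step 5 supplies the ring-A fragment.

Steps most likely to fail:

1. Step 7 (ring closure). The alkoxide may undergo reversible retro-aldol cleavage, which would erode the configuration at C2. Its enolate tautomer may lose hydroxide, or the product may be deprotonated at C3 and ring C reopened. The fallback removes the carbonyl before cyclisation. It sets out from 16, which is reduced with NaBH4 in MeOH at 0 °C to (3S)-1-[2-fluoro-4,6-dimethoxy-3-(3-methylbut-2-en-1-yl)phenyl]-3-[4-methoxy-3-(methoxymethoxy)phenyl]propane-1,3-diol F1 (both C1 epimers). With KOt-Bu in DMF at 80 °C only the C3 alkoxide can reach the C–F carbon in a six-membered closure (intramolecular SNAr on an unactivated fluoroarene whose methoxy groups are meta to fluorine), and no retro-aldol path exists. This should give (2S)-5,7-dimethoxy-2-[4-methoxy-3-(methoxymethoxy)phenyl]-8-(3-methylbut-2-en-1-yl)chroman-4-ol F2 (both C4 epimers). Oxidation with Dess–Martin periodinane in CH2Cl2 returns the route to 18.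

2. Step 6 (second metalation and acylation). Metalation may take place at the benzylic–allylic CH2 of the prenyl group or at C4 instead of C6, and the aryllithium may lose LiF before it is acylated. The fallback fixes the acyl site with bromine and makes the aryllithium by halogen–lithium exchange. It sets out from 9, which is brominated with NBS in MeCN at 0 °C ortho to fluorine and para to methoxy to give 2-bromo-1-fluoro-3,5-dimethoxybenzene F3. Metalation with LiN(i-Pr)2 in THF at −78 °C at the remaining fluorine-flanked C–H, then CuBr·SMe2 (10 mol%) and prenyl bromide, should give 1-bromo-2-fluoro-4,6-dimethoxy-3-(3-methylbut-2-en-1-yl)benzene F4. Bromine–lithium exchange with n-BuLi at −78 °C gives aryllithium 13, where the fallback rejoins the route and continues with 14 to 16.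

3. Step 8 (5-O-demethylation). The Lewis acid may reversibly open ring C and erode the configuration at C2, HI may add to the prenyl double bond, or the other ethers may be attacked. The fallback carries O5 as a MOM ether from the start, so that only the final acid step is needed. It sets out from 14 (made from 8) and commercial 3-fluoro-5-methoxyphenol.
   - The phenol is silylated (i-Pr3SiCl, imidazole, DMF) to (3-fluoro-5-methoxyphenoxy)tri(propan-2-yl)silane F5.
   - The bulky silyl ether shields its ortho positions, so n-BuLi at −78 °C should metalate between fluorine and methoxy; CuBr·SMe2 (10 mol%) and prenyl bromide then give [3-fluoro-5-methoxy-4-(3-methylbut-2-en-1-yl)phenoxy]tri(propan-2-yl)silane F6.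
   - Bu4NF in THF gives 3-fluoro-5-methoxy-4-(3-methylbut-2-en-1-yl)phenol F7, and MOMCl with i-Pr2NEt gives 1-fluoro-3-methoxy-5-(methoxymethoxy)-2-(3-methylbut-2-en-1-yl)benzene F8.
   - Metalation with n-BuLi at −78 °C between fluorine and the MOM ether, then addition of 14, gives (3S)-1-[2-fluoro-4-methoxy-6-(methoxymethoxy)-3-(3-methylbut-2-en-1-yl)phenyl]-3-hydroxy-3-[4-methoxy-3-(methoxymethoxy)phenyl]propan-1-one F9.
   - Cyclisation with NaN(SiMe3)2 as in step 7 gives (2S)-7-methoxy-5-(methoxymethoxy)-2-[4-methoxy-3-(methoxymethoxy)phenyl]-8-(3-methylbut-2-en-1-yl)-2,3-dihydro-4H-chromen-4-one F10.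
   - HCl in MeOH at 40 °C removes both MOM groups and returns the route to target 20.

**Further compounds**

F1 | step 7 | (3S)-1-[2-fluoro-4,6-dimethoxy-3-(3-methylbut-2-en-1-yl)phenyl]-3-[4-methoxy-3-(methoxymethoxy)phenyl]propane-1,3-diol | COCOc1cc([C@@H](O)CC(O)c2c(F)c(CC=C(C)C)c(OC)cc2OC)ccc1OC
F2 | step 7 | (2S)-5,7-dimethoxy-2-[4-methoxy-3-(methoxymethoxy)phenyl]-8-(3-methylbut-2-en-1-yl)chroman-4-ol | COCOc1cc([C@@H]2CC(O)c3c(OC)cc(OC)c(CC=C(C)C)c3O2)ccc1OC
F3 | step 6 | 2-bromo-1-fluoro-3,5-dimethoxybenzene | COc1cc(F)c(Br)c(OC)c1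
F4 | step 6 | 1-bromo-2-fluoro-4,6-dimethoxy-3-(3-methylbut-2-en-1-yl)benzene | COc1cc(OC)c(CC=C(C)C)c(F)c1Br
F5 | step 8 | (3-fluoro-5-methoxyphenoxy)tri(propan-2-yl)silane | COc1cc(F)cc(O[Si](C(C)C)(C(C)C)C(C)C)c1
F6 | step 8 | [3-fluoro-5-methoxy-4-(3-methylbut-2-en-1-yl)phenoxy]tri(propan-2-yl)silane | COc1cc(O[Si](C(C)C)(C(C)C)C(C)C)cc(F)c1CC=C(C)C
F7 | step 8 | 3-fluoro-5-methoxy-4-(3-methylbut-2-en-1-yl)phenol | COc1cc(O)cc(F)c1CC=C(C)C
F8 | step 8 | 1-fluoro-3-methoxy-5-(methoxymethoxy)-2-(3-methylbut-2-en-1-yl)benzene | COCOc1cc(F)c(CC=C(C)C)c(OC)c1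
F9 | step 8 | (3S)-1-[2-fluoro-4-methoxy-6-(methoxymethoxy)-3-(3-methylbut-2-en-1-yl)phenyl]-3-hydroxy-3-[4-methoxy-3-(methoxymethoxy)phenyl]propan-1-one | COCOc1cc([C@@H](O)CC(=O)c2c(F)c(CC=C(C)C)c(OC)cc2OCOC)ccc1OC
F10 | step 8 | (2S)-7-methoxy-5-(methoxymethoxy)-2-[4-methoxy-3-(methoxymethoxy)phenyl]-8-(3-methylbut-2-en-1-yl)-2,3-dihydro-4H-chromen-4-one | COCOc1cc([C@@H]2CC(=O)c3c(OCOC)cc(OC)c(CC=C(C)C)c3O2)ccc1OC
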